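The second nucleophile is the trap in this flask, and I keep the books on the starting material it catches.

| flask | starting material | first nucleophile | second nucleophile | remark | time |
|---|---|---|---|---|---|
| north-east | 5 mM | 2.1 equiv | 0.50 equiv | run made earlier |  |
| south | 5 mM | 3.3 equiv | 0.50 equiv | run made earlier |  |
| north-west | 5 mM | 1.5 equiv | 0.25 equiv | run made earlier |  |
| flask | 5.0 mM | 1.50 equiv | 0.500 equiv |  | 40 min |

| run | time / min | target / % | other capture product / % | starting material / % |
|---|---|---|---|---|
| north-east | 5.00 | 50.7 | 48.7 | 2.6 |
| north-east | 10.0 | 51.2 | 48.3 | 0 |
| north-east | 15.0 | 50.8 | 49.3 | 0.1 |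
| north-east | 20.0 | 49.6 | 47.5 | 0 |
| north-east | 25.0 | 49.5 | 46.7 | 0 |
| north-east | 30.0 | 51.3 | 47.6 | 0 |
| south | 5.00 | 51.1 | 45.1 | 0 |
| south | 10.0 | 50.8 | 46.0 | 1.3 |
| south | 15.0 | 50.2 | 47.8 | 0.3 |
| south | 20.0 | 52.7 | 46.7 | 0 |
| south | 25.0 | 52.3 | 48.3 | 0.1 |
| south | 30.0 | 50.9 | 48.6 | 0.1 |
| north-west | 2.50 | 64.1 | 24.5 | 7.7 |
| north-west | 5.00 | 70.9 | 23.5 | 1.1 |
| north-west | 10.0 | 72.3 | 23.1 | 0 |
| north-west | 15.0 | 70.8 | 22.7 | 0 |
| north-west | 30.0 | 70.5 | 23.3 | 0.6 |

(each reading ± 1 percentage point)

- ratio of target to other capture product at 3.0 s
- ratio of target to other capture product at 40 min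

- a reading or a percentage of target counts all its forms, free or not

In the north-east run the readings stay flat from 10.0 min, when the starting material reads 0%, so I take a late reading as a closed entry. The other capture product follows the charge of second nucleophile. The north-east and south runs, which differ in first nucleophile, end at 47.6% and 48.6%, within the scatter of each other. The north-west run, with half that charge of second nucleophile and less first nucleophile, ends at 23.3%. Pooled over these runs, 0.956 is my trap yield, the other capture product formed per equivalent of second nucleophile charged.

Now the ledger for this flask. The first entry gives 47.8% to other capture product, which leaves 52.2% for the remaining entries. The north-west run has this flask's charge of first nucleophile, and in its last reading 8.08% of the remainder is neither target nor other capture product. I charge the same leak here. So target closes at 48.0%, and my ratio at 40 min is 1.00. The ledger is silent at 3.0 s, since the earliest reading, 2.50 min in the north-west run, comes much later. There I expect a ratio well below one and give no figure.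

The forecast says 0.15 and 1.07, holding that “the second nucleophile is much the better trap”, and its final ratio stands above mine.

The flask gives 0.0953 and 1.03, with target, crystals counted, at 49.2% and other capture product at 47.8%.

    second nucleophile → decomposed reagent (k = 0.00209 /s)
    starting material → intermediate (k = 0.0171 /s)
    intermediate → solvolysis product (k = 0.654 /s)
    first nucleophile + intermediate → target (k = 1730 /M/s)
    crystals ⇌ target, rate k5*(cs5 - [target]) while solid is left; crystals form when [target] > cs5 (solubility = 2.00 mM, k = 0.479 /s)
    second nucleophile + intermediate → other capture product (k = 57200 /M/s)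

In this flask the second nucleophile stands at 0% by 4.00 min, and that shortage is the largest single effect on the final ratio: the simulated run that keeps it from running short ends at 0.0883 against 1.03. In the neighbour with 2.50 equiv of first nucleophile, the trap yield again gives 47.8% other capture product. The leak in the last reading of the north-east run, the nearest charge of first nucleophile, is 2.10%, and it gives a ratio of 1.07. That neighbour computes 1.07.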